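The data were generated by integration with made-up constants, and the scatter is random.

Answer 3 questions with one quantity.

the same everywhere: left-handed substrate 0.14 M; right-handed substrate 0.14 M; free catalyst 0.26 mol%; added ligand 2.1 mM
- winter: partner 3 equiv; impurity 46 µM; run made earlier
- noon: partner 3 equiv; impurity 100 µM; run made earlier
- Tuesday's: partner 3.00 equiv; impurity 45 µM; time 2.0 h
- Thursday's: partner 3.00 equiv; impurity 200 µM; time 2.0 h

- winter (time / min: right-handed substrate / %, left-handed substrate / %, left-handed product / %): 15.0: 50, 43, 6; 30.0: 47, 39, 13; 50.0: 41, 33, 15; 60.0: 42, 34, 17; 80.0: 40, 29, 22
- noon (time / min: right-handed substrate / %, left-handed substrate / %, left-handed product / %): 8.00: 48, 45, 3; 20.0: 46, 40, 13; 40.0: 46, 39, 9; 60.0: 48, 36, 15; 80.0: 41, 30, 21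

(scatter of a reading: 2 percentage points)

- free catalyst is single-handed; left-handed substrate and right-handed substrate are mirror images of each other, charged as a racemate, each of them at the stated concentration
- the analysis behind the earlier runs scatters by 2 percentage points, standard deviation
- steps that have been proposed: free catalyst + added ligand <-> idle complex; free catalyst + left-handed substrate <-> catalyst intermediate A; free catalyst + right-handed substrate <-> catalyst intermediate B; 2 free catalyst <-> resting dimer; partner + catalyst intermediate A -> free catalyst + left-handed product; free catalyst + impurity -> spent catalyst; partner + catalyst intermediate B -> free catalyst + right-handed product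
- an excess is the difference of the two amounts in percent of their sum
- an excess is below zero if the other one leads

* which one finishes higher in excess of right-handed substrate over left-handed substrate among what is left of the two ("neither" within 2 percentage points) (Tuesday's / Thursday's / neither)
* excess of right-handed substrate over left-handed substrate among what is left of the two at the end, Tuesday's
* excess of right-handed substrate over left-handed substrate among what is left of the two at the end, Thursday's

Start from the proposed step free catalyst + impurity -> spent catalyst. It runs one way, one for one. So divide c(impurity) by the charged c(free catalyst), 364 µM. Tuesday's gives 12.4% and Thursday's gives 54.9%. Call this the dead share: the part of the catalyst lost for good once the impurity has reacted.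

Now read the last rows of the tables, at 80.0 min. The winter run shows 29% left-handed and 40% right-handed substrate. The noon run shows 30% and 41%. Take the log of each substrate's remaining part of its own charge, and divide left-handed by right-handed. This is the selectivity factor: 2.44 for winter, 2.57 for noon. Use the mean, 2.51.

Read the left-handed column against the dead shares next. Winter has 12.6% and noon has 27.5%. Yet their left-handed readings differ by less than the scatter, so these two rows give no test of the dead share. Assume it anyway. Divide each log loss of left-handed substrate by the live share, one minus the dead share, and by the time. The mean is 0.00830 min⁻¹.

Scale to 2.0 h. Tuesday's log loss is 0.873 and Thursday's is 0.449. Divide each by the selectivity factor for the right-handed loss. My excesses are 25.7% for Tuesday's and 13.4% for Thursday's.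

The forecast names Tuesday's, with 22% and 18%, on the ground that “Impurity kills catalyst but leaves selectivity unchanged”. Its gap is narrower than mine.

The flask gives 27.4% for Tuesday's and 16.5% for Thursday's, so Tuesday's finishes higher.

    free catalyst + added ligand ⇌ idle complex, settled at all times (K = 5500 M⁻¹)
    free catalyst + left-handed substrate ⇌ catalyst intermediate A (K = 8.30 M⁻¹, k = 26000 M⁻¹ min⁻¹)
    free catalyst + right-handed substrate ⇌ catalyst intermediate B (K = 94.0 M⁻¹, k = 8300 M⁻¹ min⁻¹)
    2 free catalyst ⇌ resting dimer, settled at all times (K = 26000 M⁻¹)
    partner + catalyst intermediate A → free catalyst + left-handed product (k = 190 M⁻¹ min⁻¹)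
    free catalyst + impurity → spent catalyst (k = 8000 M⁻¹ min⁻¹)
    partner + catalyst intermediate B → free catalyst + right-handed product (k = 5.90 M⁻¹ min⁻¹)

At 0.715 h in Thursday's, catalyst intermediate B falls back 39 times faster than it goes on. At the end spent catalyst stands at 54.9% in Thursday's against a dead share of 54.9%, and at 12.4% in Tuesday's against 12.4%. One more flask, like Thursday's but with 1 mol% of free catalyst, has a dead share of 14.3%. Its spent catalyst stands at 14.3% and its excess at 72.6%.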